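**Plan**
- Retrosynthesis: the hemiketal (C8'–O7') is opened to its ring–chain tautomer, a 4‑hydroxybenzoyl ketone; the C3–C2 bond of the benzofuranone is then cut by a retro 1,2‑acyl shift to a 2,3‑epoxy‑2,3‑diarylchroman‑4‑one, and the flavonol 3‑OH is traced to a flavone 2,3‑oxide.
- Enabling feature: benzofuranone C2 (the spiro atom) carries ring oxygen O1, the ring carbonyl C3 and a second, masked carbonyl (hemiketal carbon C8'). This O–C(aryl)(C=O)(C=O) array is the footprint of an acyl carbon moving from C3 to the acetal‑like C2 of an isoflavone oxide, contracting the six‑membered pyranone to the five‑membered furanone.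
- The bis‑chromone precursor is cut at O1–C2 and C2–C3 (Baker–Venkataraman) to an aryl ester, made by carbonylative union of 8‑iodo‑tri‑O‑benzylapigenin with a tri‑O‑benzyl deoxybenzoin.
- Forward order of rings: isoflavone pyranone (step 5), two oxiranes (step 6), benzofuranone by ring contraction together with the flavonol (step 7), dihydrofuran hemiketal last (step 8).
- Stereochemistry: catalyst‑controlled epoxidation sets the (2R,3R)‑isoflavone oxide; the acyl shift relays it with inversion to the quaternary carbon; the hemiketal carbon settles thermodynamically.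

Key step: step 7

Remark on the chemistry: the hemiketal carbon is taken to equilibrate by ring–chain tautomerism, and the target to be its favoured epimer (hydroxyl syn to the benzofuranone C3 carbonyl, aryl group syn to ring oxygen O1), so only the spiro carbon has to be set by the route.

**Route**

Step 1
Reactants: 1 apigenin
Product: 2 5,7-bis(benzyloxy)-2-[4-(benzyloxy)phenyl]-4H-chromen-4-one
Conditions: BnBr (4.5 equiv), K2CO3, DMF, 80 °C
Reagents that add atoms: benzyl bromide, BrCc1ccccc1
Why: Williamson etherification, in which excess reagent and heat should also cap the chelated 5‑OH, as is needed for the regiochemistry of step 2.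

Step 2
Reactants: 2 tri-O-benzylapigenin
Product: 3 5,7-bis(benzyloxy)-2-[4-(benzyloxy)phenyl]-8-iodo-4H-chromen-4-one
Conditions: NIS (1.1 equiv), TFA (cat.), CH2Cl2/MeCN, 0 °C to rt
Reagents that add atoms: N-iodosuccinimide, O=C1CCC(=O)N1I
Why: Electrophilic aromatic iodination, which in 5,7‑di‑O‑alkyl flavones should go to C8 of ring A (para to 5‑OBn, ortho to 7‑OBn), C6 being shielded between two benzyloxy groups.

Step 3
Reactants: 4 1-(2,4,6-trihydroxyphenyl)-2-(4-hydroxyphenyl)ethan-1-one
Product: 5 1-[2,4-bis(benzyloxy)-6-hydroxyphenyl]-2-[4-(benzyloxy)phenyl]ethan-1-one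
Conditions: BnBr (3.05 equiv), K2CO3, acetone, reflux
Reagents that add atoms: benzyl bromide, BrCc1ccccc1
Why: Williamson etherification that should stop at the tri‑ether because the last ortho hydroxyl is hydrogen‑bonded to the ketone, the usual selectivity of phloroacylophenones.

Step 4
Reactants: 3 8-iodo-tri-O-benzylapigenin; 5 tri-O-benzyl deoxybenzoin
Product: 6 3,5-bis(benzyloxy)-2-{[4-(benzyloxy)phenyl]acetyl}phenyl 5,7-bis(benzyloxy)-2-[4-(benzyloxy)phenyl]-4-oxo-4H-chromene-8-carboxylate
Conditions: Pd(OAc)2 (5 mol %), Xantphos (6 mol %), Et3N, CO (1 atm), toluene, 90 °C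
Reagents that add atoms: carbon monoxide, [C-]#[O+]
Why: Palladium‑catalysed aryloxycarbonylation (Heck carbonylation) of an aryl iodide with a phenol, in which CO insertion relieves the congestion at the di‑ortho‑substituted arylpalladium and the phenoxide of 5 captures the acyl complex.

Step 5
Reactants: 6 aryl ester
Product: 8 5,7-bis(benzyloxy)-3-[4-(benzyloxy)phenyl]-2-{5,7-bis(benzyloxy)-2-[4-(benzyloxy)phenyl]-4-oxo-4H-chromen-8-yl}-4H-chromen-4-one, via 1,3-diketone 7 (not isolated)
Conditions: KOtBu (2.5 equiv), THF, 0 °C to rt; aq. HCl work-up; then TsOH·H2O (10 mol %), toluene, 80 °C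
Reagents that add atoms: none
Why: Baker–Venkataraman rearrangement (the benzyl ketone enolate is acylated intramolecularly by the aryl ester) followed by acid cyclodehydration of the o‑hydroxyaryl 1,3‑diketone, the standard entry to 2‑substituted isoflavones.

Step 6
Reactants: 8 bis-chromone
Product: 9 bis-epoxide of 8 with a (2R,3R)-2,3-epoxide on the isoflavone ring (chromanone numbering) and a 2,3-epoxide on the flavone ring (either cis-fused epimer)
Conditions: [N,N'-bis(3,5-di-tert-butylsalicylidene)-trans-1,2-cyclohexanediaminato]MnCl (trivalent manganese, 10 mol %; ligand enantiomer chosen for the (2R,3R)-oxide), DMDO (acetone solution, 5 equiv in portions), CH2Cl2, 4 Å MS, −20 °C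
Reagents that add atoms: dimethyldioxirane, CC1(C)OO1
Why: Jacobsen–Katsuki epoxidation with the oxomanganese species generated from DMDO, a reaction type established on isoflavones and run cold so that the uncatalysed dioxirane pathway stays slow, should epoxidise both chromone double bonds, the salen ligand choosing the face of the isoflavone C2=C3 bond and so setting C2 and C3 as (2R,3R) (the sense of induction is to be established in a trial run), while the configuration of the flavone oxide is without consequence because step 7 erases it.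

Step 7
Reactants: 9 bis-epoxide
Product: 10 (2R)-4,6-bis(benzyloxy)-2-[4-(benzyloxy)benzoyl]-2-{5,7-bis(benzyloxy)-2-[4-(benzyloxy)phenyl]-3-hydroxy-4-oxo-4H-chromen-8-yl}-1-benzofuran-3(2H)-one
Conditions: Sc(OTf)3 (10 mol %), toluene/CH2Cl2, −60 °C to −10 °C
Reagents that add atoms: none
Why: Proposed new method: Sc(OTf)3 should ionise the acetal‑type C2–O bond of the isoflavone oxide (cation stabilised by ring oxygen O1 and the 2,6‑dioxygenated aryl group, the regiochemistry known from acid alcoholysis of isoflavone oxides at C2) while the ring acyl carbon C4 shifts from C3 to C2 and C3 becomes the 4‑(benzyloxy)benzoyl carbonyl; the closest known reaction type is the Lewis acid promoted 1,2‑acyl shift of α,β‑epoxy ketones to 1,3‑dicarbonyl compounds, including its ring‑contracting form (isophorone oxide to 2‑formyl‑2,4,4‑trimethylcyclopentanone), which to my knowledge has not been shown on 2,3‑diaryl‑2,3‑epoxychromanones. The five‑membered benzofuranone ring is closed by ring contraction, the C4–C2 bond forming through a bridged three‑centre (C2–C3–C4) transition state as the C3–C4 bond of the pyranone breaks. The new quaternary centre C2 is controlled by the epoxide: the acyl carbon should enter anti to the departing oxygen (inversion at the migration terminus, the course established for acyl shifts of epoxy ketones), so the (2R,3R)‑oxide should give (2R)‑10 (the descriptor stays R only because the substituent set changes) while the C3 centre is erased. The step needs acyl rather than aryl migration, which the high migratory aptitude of acyl groups in this manifold and the congestion of a geminal diaryl centre next to the di‑ortho‑substituted aryl group should secure, and it needs stereospecificity, which low temperature and a weakly polar solvent should favour by keeping ionisation and migration concerted. In the same flask the flavone oxide should open at its C2 and lose the C3 proton (the known acid isomerisation of flavone oxides), giving the flavonol 3‑OH.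

Step 8
Reactants: 10 hexabenzyl ketone
Product: 12 (2S,8'R)-3',4,5',6,8'-pentahydroxy-2',8'-bis(4-hydroxyphenyl)-3H,4'H,8'H-spiro[1-benzofuran-2,9'-furo[2,3-h]chromene]-3,4'-dione, via open keto phenol 11 (not isolated)
Conditions: H2 (1 atm), Pd/C (10 wt %), THF/MeOH, rt
Reagents that add atoms: none
Why: Hydrogenolysis of the six aryl benzyl ethers frees the flavonol 7‑OH ortho to the quaternary carbon, which should add 5‑exo‑trig to the 4‑hydroxybenzoyl carbonyl, the reversible hemiketal settling as the (8'R) epimer with its hydroxyl hydrogen‑bonded syn to the C3 carbonyl (the spiro descriptor changes from R to S only because the CIP ranking of the two carbonyl‑derived carbons switches).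

**Compound list**

1 | apigenin, 5,7-dihydroxy-2-(4-hydroxyphenyl)-4H-chromen-4-one | O=c1cc(-c2ccc(O)cc2)oc2cc(O)cc(O)c12 | starting material
2 | 5,7-bis(benzyloxy)-2-[4-(benzyloxy)phenyl]-4H-chromen-4-one | O=c1cc(-c2ccc(OCc3ccccc3)cc2)oc2cc(OCc3ccccc3)cc(OCc3ccccc3)c12 | intermediate
3 | 5,7-bis(benzyloxy)-2-[4-(benzyloxy)phenyl]-8-iodo-4H-chromen-4-one | O=c1cc(-c2ccc(OCc3ccccc3)cc2)oc2c(I)c(OCc3ccccc3)cc(OCc3ccccc3)c12 | intermediate
4 | 1-(2,4,6-trihydroxyphenyl)-2-(4-hydroxyphenyl)ethan-1-one | O=C(Cc1ccc(O)cc1)c1c(O)cc(O)cc1O | starting material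
5 | 1-[2,4-bis(benzyloxy)-6-hydroxyphenyl]-2-[4-(benzyloxy)phenyl]ethan-1-one | O=C(Cc1ccc(OCc2ccccc2)cc1)c1c(O)cc(OCc2ccccc2)cc1OCc1ccccc1 | intermediate
6 | 3,5-bis(benzyloxy)-2-{[4-(benzyloxy)phenyl]acetyl}phenyl 5,7-bis(benzyloxy)-2-[4-(benzyloxy)phenyl]-4-oxo-4H-chromene-8-carboxylate | O=C(Cc1ccc(OCc2ccccc2)cc1)c1c(OC(=O)c2c(OCc3ccccc3)cc(OCc3ccccc3)c3c(=O)cc(-c4ccc(OCc5ccccc5)cc4)oc23)cc(OCc2ccccc2)cc1OCc1ccccc1 | intermediate
7 | 1-[2,4-bis(benzyloxy)-6-hydroxyphenyl]-2-[4-(benzyloxy)phenyl]-3-{5,7-bis(benzyloxy)-2-[4-(benzyloxy)phenyl]-4-oxo-4H-chromen-8-yl}propane-1,3-dione | O=C(c1c(O)cc(OCc2ccccc2)cc1OCc1ccccc1)C(c1ccc(OCc2ccccc2)cc1)C(=O)c1c(OCc2ccccc2)cc(OCc2ccccc2)c2c(=O)cc(-c3ccc(OCc4ccccc4)cc3)oc12 | intermediate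
8 | 5,7-bis(benzyloxy)-3-[4-(benzyloxy)phenyl]-2-{5,7-bis(benzyloxy)-2-[4-(benzyloxy)phenyl]-4-oxo-4H-chromen-8-yl}-4H-chromen-4-one | O=c1c(-c2ccc(OCc3ccccc3)cc2)c(-c2c(OCc3ccccc3)cc(OCc3ccccc3)c3c(=O)cc(-c4ccc(OCc5ccccc5)cc4)oc23)oc2cc(OCc3ccccc3)cc(OCc3ccccc3)c12 | intermediate
9 | bis-epoxide of 8: (2R,3R)-2,3-epoxide on the isoflavone ring, 2,3-epoxide on the flavone ring (either cis-fused epimer, centres left open) | O=C1c2c(OCc3ccccc3)cc(OCc3ccccc3)cc2O[C@]2(c3c(OCc4ccccc4)cc(OCc4ccccc4)c4c3OC3(c5ccc(OCc6ccccc6)cc5)OC3C4=O)O[C@]12c1ccc(OCc2ccccc2)cc1 | intermediate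
10 | (2R)-4,6-bis(benzyloxy)-2-[4-(benzyloxy)benzoyl]-2-{5,7-bis(benzyloxy)-2-[4-(benzyloxy)phenyl]-3-hydroxy-4-oxo-4H-chromen-8-yl}-1-benzofuran-3(2H)-one | O=C1c2c(OCc3ccccc3)cc(OCc3ccccc3)cc2O[C@@]1(C(=O)c1ccc(OCc2ccccc2)cc1)c1c(OCc2ccccc2)cc(OCc2ccccc2)c2c(=O)c(O)c(-c3ccc(OCc4ccccc4)cc3)oc12 | intermediate
11 | (2R)-4,6-dihydroxy-2-(4-hydroxybenzoyl)-2-[3,5,7-trihydroxy-2-(4-hydroxyphenyl)-4-oxo-4H-chromen-8-yl]-1-benzofuran-3(2H)-one | O=C1c2c(O)cc(O)cc2O[C@@]1(C(=O)c1ccc(O)cc1)c1c(O)cc(O)c2c(=O)c(O)c(-c3ccc(O)cc3)oc12 | intermediate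
12 | (2S,8'R)-3',4,5',6,8'-pentahydroxy-2',8'-bis(4-hydroxyphenyl)-3H,4'H,8'H-spiro[1-benzofuran-2,9'-furo[2,3-h]chromene]-3,4'-dione | O=C1c2c(O)cc(O)cc2O[C@@]12c1c(cc(O)c3c(=O)c(O)c(-c4ccc(O)cc4)oc13)O[C@]2(O)c1ccc(O)cc1 | target

**Step count and risks**

Total step count: 8. Longest linear sequence: 7 steps (steps 1, 2, 4, 5, 6, 7 and 8 from apigenin); step 3 is the side branch.

Steps most likely to fail:

Step 7. The 4‑(benzyloxy)phenyl group may migrate in place of the acyl carbon, or the oxide may ionise to a free oxocarbenium ion so that the acyl group enters on either face and stereochemical fidelity is lost. The fallback sets out from 3 and comes back at 10, building the quaternary centre by enolate chemistry instead. Commercial 4,6-dihydroxy-1-benzofuran-3(2H)-one is dibenzylated (BnBr, K2CO3) to 4,6-bis(benzyloxy)-1-benzofuran-3(2H)-one F1. Palladium‑catalysed ketone α‑arylation of F1 with 3 (Pd(OAc)2, XPhos, NaOtBu, toluene) should give the 2-aryl benzofuranone F2. O‑Acylation with 4-(benzyloxy)benzoyl chloride and Et3N gives the enol ester F3. A 4‑pyrrolidinopyridine‑catalysed O‑to‑C acyl transfer (Steglich/Black type) should then give the racemic 2-aroyl-2-aryl ketone, from which the (R)-enantiomer F4 is separated from its (S)-antipode F5 on a chiral stationary phase. DMDO epoxidation of the flavone double bond of F4 gives the flavone oxide F6, and TsOH isomerises it to the flavonol 10.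

Step 6. Oxygen transfer from the bulky oxomanganese species to the tetrasubstituted double bond, shielded by the perpendicular aryl group, may be slow, so that the uncatalysed dioxirane pathway takes over and facial selectivity is poor. The fallback sets out from 8 and comes back at 10, replacing asymmetric catalysis by resolution. DMDO alone (CH2Cl2/acetone, 0 °C to rt) gives the racemic bis‑epoxide, that is 9 together with the stereoisomers carrying the (2S,3S)-isoflavone oxide F7. Step 7 on this mixture gives 10 together with its enantiomer, the (2S)-ketone F8, and preparative chromatography on a chiral stationary phase (amylose tris(3,5-dimethylphenylcarbamate), supercritical CO2/alcohol) delivers 10.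

Step 8. Hydrogenolysis may also cleave the benzylic C–O bonds at the quaternary carbon or at the hemiketal carbon, or reduce the diaryl ketone before it is captured as the hemiketal. The fallback sets out from 10 and comes back at 12, using non‑reductive Lewis acid debenzylation: BCl3 with pentamethylbenzene as benzyl cation scavenger (CH2Cl2, −78 °C), then aqueous methanol work‑up to hydrolyse boron chelates. It passes through 11 and makes no compound outside the list (none, F0).

Further compounds
F1 | step 7 | 4,6-bis(benzyloxy)-1-benzofuran-3(2H)-one | O=C1COc2cc(OCc3ccccc3)cc(OCc3ccccc3)c12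
F2 | step 7 | 4,6-bis(benzyloxy)-2-{5,7-bis(benzyloxy)-2-[4-(benzyloxy)phenyl]-4-oxo-4H-chromen-8-yl}-1-benzofuran-3(2H)-one (racemic, enolisable) | O=C1C(c2c(OCc3ccccc3)cc(OCc3ccccc3)c3c(=O)cc(-c4ccc(OCc5ccccc5)cc4)oc23)Oc2cc(OCc3ccccc3)cc(OCc3ccccc3)c12
F3 | step 7 | 4,6-bis(benzyloxy)-2-{5,7-bis(benzyloxy)-2-[4-(benzyloxy)phenyl]-4-oxo-4H-chromen-8-yl}-1-benzofuran-3-yl 4-(benzyloxy)benzoate | O=C(Oc1c(-c2c(OCc3ccccc3)cc(OCc3ccccc3)c3c(=O)cc(-c4ccc(OCc5ccccc5)cc4)oc23)oc2cc(OCc3ccccc3)cc(OCc3ccccc3)c12)c1ccc(OCc2ccccc2)cc1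
F4 | step 7 | (2R)-4,6-bis(benzyloxy)-2-[4-(benzyloxy)benzoyl]-2-{5,7-bis(benzyloxy)-2-[4-(benzyloxy)phenyl]-4-oxo-4H-chromen-8-yl}-1-benzofuran-3(2H)-one | O=C1c2c(OCc3ccccc3)cc(OCc3ccccc3)cc2O[C@@]1(C(=O)c1ccc(OCc2ccccc2)cc1)c1c(OCc2ccccc2)cc(OCc2ccccc2)c2c(=O)cc(-c3ccc(OCc4ccccc4)cc3)oc12
F5 | step 7 | (2S)-enantiomer of F4 | O=C1c2c(OCc3ccccc3)cc(OCc3ccccc3)cc2O[C@]1(C(=O)c1ccc(OCc2ccccc2)cc1)c1c(OCc2ccccc2)cc(OCc2ccccc2)c2c(=O)cc(-c3ccc(OCc4ccccc4)cc3)oc12
F6 | step 7 | flavone 2,3-oxide of F4 (either cis-fused epimer) | O=C1c2c(OCc3ccccc3)cc(OCc3ccccc3)cc2O[C@@]1(C(=O)c1ccc(OCc2ccccc2)cc1)c1c(OCc2ccccc2)cc(OCc2ccccc2)c2c1OC1(c3ccc(OCc4ccccc4)cc3)OC1C2=O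
F7 | step 6 | bis-epoxide of 8 with the (2S,3S)-isoflavone oxide (flavone oxide as either cis-fused epimer) | O=C1c2c(OCc3ccccc3)cc(OCc3ccccc3)cc2O[C@@]2(c3c(OCc4ccccc4)cc(OCc4ccccc4)c4c3OC3(c5ccc(OCc6ccccc6)cc5)OC3C4=O)O[C@@]12c1ccc(OCc2ccccc2)cc1
F8 | step 6 | (2S)-enantiomer of 10 | O=C1c2c(OCc3ccccc3)cc(OCc3ccccc3)cc2O[C@]1(C(=O)c1ccc(OCc2ccccc2)cc1)c1c(OCc2ccccc2)cc(OCc2ccccc2)c2c(=O)c(O)c(-c3ccc(OCc4ccccc4)cc3)oc12
F0 | step 8 | none | none
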